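Start from the level the dissolved starting material can hold, not from the solid, and ask who finishes before whom.

solid substrate 0.057 M; partner 0.0741 M; protic impurity 0.0114 M; time 3.0 min

    partner + protic impurity → quenched reagent (k1 = 27 /M/s)
    2 starting material → side product (k2 = 0.79 /M/s)
    starting material + partner → target (k3 = 0.41 /M/s)
    solid substrate ⇌ starting material, rate k4*(cs4 - [starting material]) while solid is left; crystals form when [starting material] > cs4 (cs4 = 2.1 mM, k4 = 0.072 /s)

- how much target there is at 3.0 min, in percent of the solid substrate charged
- the change that raises the amount of target at 3.0 min, in percent of the solid substrate charged most ("none" if none brings more than 2 percentage points) (east / north-east / south-east / none)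
- amount of target at 3.0 min, in percent of the solid substrate charged, after east

- east: doubling the solubility in step 4, all else as stated
- north-east: doubling the amount of partner, all else as stated
- south-east: doubling the dissolution coefficient of step 4, all else as stated

- percent here means solid substrate units held: one side product counts as two
- a step written with two of one species runs at k times the square of its concentration and takes two of it each time
- solid substrate is a solid; its amount is given per volume of the solution
- at the start none of the solid substrate is in solution
- run time (flask): 3.0 min

On the fastest rung the protic impurity quenches partner, with a half-life of 2.3 s for partner with the charges held, and I count 0.0627 M of partner afterwards. Next comes a tank. The solid feeds in proportion to the gap below solubility, and partner drains starting material at a pseudo-first-order 0.0257 /s. Where inflow meets outflow stands the holding level, 1.55 mM, which is the solubility times the dissolution coefficient over the sum of that coefficient and the drain. The tank approaches it in about 10.2 s.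

The loss to side product, 0.00245 /s, is less than the drain, so I drop it as a small correction. Over the whole run, dissolution into a solution kept empty could deliver 47.7 % by 3.0 min, less than the charge, so solid stays present.

Target therefore forms at 3.98 × 10⁻⁵ M/s, and after the lag that makes 11.8 %, with partner held at its level after the quench. Doubling the solubility doubles the level and gives 23.7 %. That is more than doubled partner, 20.0 %, or a doubled dissolution coefficient, 14.0 %. I commit to east.

The forecast gives 11.2 %, east and 20.9 %, on the ground that “dissolved substrate sits at a quasi-steady ~1.5 mM below saturation with plenty of solid left”.

The simulation gives 11.1 %, east with a gain of 9.8 percentage points, and 20.9 %. Dissolved starting material in this flask stands at 1.55 mM at 3.00 min, against my 1.55 mM. Now take the neighbour charged with 0.046 M of protic impurity. Its quench leaves 0.0281 M of partner, so the holding level rises to 1.81 mM, while the weaker drain gives 6.15 % of target. That flask stands at 1.78 mM of starting material and 5.66 % of target.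

(The numbers of this flask belong to no real substance; the run is a simulation.)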